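**Retrosynthetic overview**

1. The side chain is numbered C1' (benzylic CH2) to C15' (CMe2); the tetrahydrofuran is O–C12'–C13'–C14'–C15'. Late disconnections: quinone from a 2,5-dimethoxyarene (oxidative demethylation); C5' acetate; C1'–C2' and C3'–CH3 from methylalumination/benzylation of a terminal alkyne; C4'–C5' from asymmetric propargylation of an enal.
2. The tetrahydrofuran comes from a (5S)-2,2-dimethyloxolan-3-one, made by an enantioselective O-to-C ring contraction (Petasis–Ferrier type, C12'–C13' bond) of a 4-methylene-1,3-dioxolane. That acetal is assembled from 8-oxogeranyl silyl ether (C5'–C12'), 2-hydroxyisobutyric acid (ring O, C14', C15', both methyls) and one CH2 (C13').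
3. Enabling feature: the ring oxygen lies between C12', an allylic carbon at the aldehyde oxidation level (an oxocarbenium ion there is stabilised by O and by the C10'=C11' alkene), and the quaternary C15', which carries the carbinol C14' and has no hydrogen. The O–C15'(Me)2–C14' edge is therefore a masked α-hydroxy acid whose enol can only form toward C13'.
4. Ring order: the benzene ring is bought and only oxidised at the end; a temporary dioxolanone ring is made in step 4 and consumed in step 6; the tetrahydrofuran is the only ring of the skeleton that is closed, and so the last.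

Key step: step 6

Remark: the sense of induction of the chiral acid in step 11 is assigned by analogy with related allylboration reactions; should it prove opposite, the antipodal acid is used.

**Route**

Step 1
Reactants: 1 geraniol
Product: 2 tert-butyl{[(2E)-3,7-dimethylocta-2,6-dien-1-yl]oxy}dimethylsilane
Conditions: TBSCl, imidazole, CH2Cl2, 0 °C to rt
Reagents that add atoms: tert-butyldimethylsilyl chloride, CC(C)(C)[Si](C)(C)Cl
Why: Imidazole-promoted silylation of the primary allylic alcohol masks C5'–OH with a group that survives steps 2 to 8 and can later be removed in the presence of a hindered secondary silyl ether; no stereocentre is involved.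

Step 2
Reactants: 2 tert-butyl{[(2E)-3,7-dimethylocta-2,6-dien-1-yl]oxy}dimethylsilane
Product: 4 (2E,6E)-8-[(tert-butyldimethylsilyl)oxy]-2,6-dimethylocta-2,6-dienal, via allylic alcohol 3 (not isolated)
Conditions: SeO2 (0.1 equiv), t-BuOOH, salicylic acid (0.1 equiv), CH2Cl2, rt; crude mixture then MnO2, CH2Cl2, rt
Reagents that add atoms: selenium dioxide, O=[Se]=O; tert-butyl hydroperoxide, CC(C)(C)OO
Why: Catalytic SeO2 allylic oxidation (ene reaction then [2,3]-sigmatropic shift) should select the E-methyl group of the distal, more electron-rich trisubstituted alkene, and MnO2 then takes allylic alcohol 3 to the (E)-enal, so C12' reaches the aldehyde level with the C10'=C11' geometry of the target.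

Step 3
Reactants: 5 2-hydroxy-2-methylpropanoic acid
Product: 6 trimethylsilyl 2-methyl-2-[(trimethylsilyl)oxy]propanoate
Conditions: Me3SiCl (2.2 equiv), Et3N (2.3 equiv), CH2Cl2, 0 °C to rt; distillation
Reagents that add atoms: chlorotrimethylsilane, C[Si](C)(C)Cl
Why: Double silylation of the hydroxy acid gives the volatile bis-silyl derivative needed for aprotic acetalisation.

Step 4
Reactants: 4 (2E,6E)-8-[(tert-butyldimethylsilyl)oxy]-2,6-dimethylocta-2,6-dienal; 6 trimethylsilyl 2-methyl-2-[(trimethylsilyl)oxy]propanoate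
Product: 7 2-[(2E,6E)-8-[(tert-butyldimethylsilyl)oxy]-6-methylocta-2,6-dien-2-yl]-5,5-dimethyl-1,3-dioxolan-4-one (racemic at C2)
Conditions: Me3SiOTf (5 mol %), CH2Cl2, −78 °C; pyridine quench
Reagents that add atoms: none
Why: Noyori acetalisation of an aldehyde with a bis-silylated α-hydroxy acid is driven by loss of hexamethyldisiloxane and runs at −78 °C, so the enal should not isomerise; the new acetal carbon is racemic, which does not matter because it becomes planar in step 6.

Step 5
Reactants: 7 2-[(2E,6E)-8-[(tert-butyldimethylsilyl)oxy]-6-methylocta-2,6-dien-2-yl]-5,5-dimethyl-1,3-dioxolan-4-one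
Product: 8 2-[(2E,6E)-8-[(tert-butyldimethylsilyl)oxy]-6-methylocta-2,6-dien-2-yl]-5,5-dimethyl-4-methylidene-1,3-dioxolane (racemic at C2)
Conditions: Cp2TiMe2 (2.5 equiv), toluene/THF, 65 °C, dark; filtration through basic alumina
Reagents that add atoms: dimethyltitanocene Cp2TiMe2, [CH3-].[CH3-].[Ti+4].c1cc[cH-]c1.c1cc[cH-]c1
Why: Petasis methylenation (Cp2TiMe2 as thermal source of Cp2Ti=CH2, [2+2] then cycloreversion) converts the lactone carbonyl of 1,3-dioxolan-4-ones into the exocyclic enol ether under non-acidic conditions that leave the acetal, silyl ether and alkenes alone, and 65 °C should be too low for a Claisen shift of the allyl vinyl ether array.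

Step 6
Reactants: 8 2-[(2E,6E)-8-[(tert-butyldimethylsilyl)oxy]-6-methylocta-2,6-dien-2-yl]-5,5-dimethyl-4-methylidene-1,3-dioxolane
Product: 10 (5S)-5-[(2E,6E)-8-[(tert-butyldimethylsilyl)oxy]-6-methylocta-2,6-dien-2-yl]-2,2-dimethyloxolan-3-one, via oxocarbenium enol ion pair 9 (not isolated)
Conditions: 3,3'-bis(2,4,6-triisopropylphenyl)-1,1'-binaphthyl-2,2'-diyl N-triflylphosphoramide (C51H57F3NO5PS, 5 mol %, enantiomer giving (S)-10), 4 Å molecular sieves, toluene, −60 °C; Et3N quench
Reagents that add atoms: none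
Why: Proposed new method: the chiral acid should protonate the enol-ether oxygen of 8 and cleave its bond to the acetal carbon, giving the allyl-stabilised (E)-oxocarbenium ion 9 whose tethered enol is hydrogen-bonded to the chiral phosphoramidate anion; attack of the enol CH2 (C13') on the oxocarbenium carbon (C12') then forms the C12'–C13' bond and returns the proton. The closest known reactions are the aluminium-promoted Petasis–Ferrier-type rearrangement of 4-methylene-1,3-dioxolanes to oxolan-3-ones and oxolan-3-ols with achiral Lewis acids, the chiral-phosphoric-acid-catalysed aza-Petasis–Ferrier rearrangement of hemiaminal vinyl ethers, and chiral Brønsted-acid-catalysed Prins cyclisations through oxocarbenium ion pairs. The tetrahydrofuran closes by a 5-(enolendo)-endo-trig C–C bond formation, a net 1,3 O-to-C shift that contracts the acetal onto carbon, which is accessible for cationic oxocarbenium electrophiles as the aluminium version shows. The only new stereocentre, C12', is set by the chiral counter-anion, which should shield one face of the planar oxocarbenium ion, so both enantiomers of racemic 8 converge on (S)-10; the two E alkenes are not involved. The step needs closure at C12' instead of the vinylogous position C10' (five- against seven-membered ring), C- instead of O-recombination and no proton loss from C9'; the five-membered transition state, the methyl group on C11' and the quaternary C15' (no α-hydrogen, one possible enol, gem-dialkyl compression) should secure this, and the low temperature should suppress reversal. Residual (R)-10 is not carried on, because step 7 turns it into a separable diastereomer.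

Step 7
Reactants: 10 (5S)-5-[(2E,6E)-8-[(tert-butyldimethylsilyl)oxy]-6-methylocta-2,6-dien-2-yl]-2,2-dimethyloxolan-3-one
Product: 11 (3S,5S)-5-[(2E,6E)-8-[(tert-butyldimethylsilyl)oxy]-6-methylocta-2,6-dien-2-yl]-2,2-dimethyloxolan-3-ol (3,5-cis)
Conditions: (R)-2-methyl-CBS-oxazaborolidine, (R)-1-methyl-3,3-diphenyltetrahydro-1H,3H-pyrrolo[1,2-c][1,3,2]oxazaborole (C18H20BNO, 0.2 equiv), catecholborane, toluene, −78 °C; MeOH, aq. NaHCO3; chromatography
Reagents that add atoms: none
Why: Corey–Bakshi–Shibata reduction distinguishes the quaternary C15' side (large) from the C13' methylene (small), so the (R)-oxazaborolidine should give the (14'S)-carbinol, which for the (12'S)-ketone is the 3,5-cis alcohol also favoured by hydride attack anti to the C12' substituent; any (12'R)-ketone becomes the trans diastereomer and is removed by chromatography, and catecholborane does not hydroborate the alkenes.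

Step 8
Reactants: 11 (3S,5S)-5-[(2E,6E)-8-[(tert-butyldimethylsilyl)oxy]-6-methylocta-2,6-dien-2-yl]-2,2-dimethyloxolan-3-ol
Product: 12 tert-butyl{[(3S,5S)-5-[(2E,6E)-8-[(tert-butyldimethylsilyl)oxy]-6-methylocta-2,6-dien-2-yl]-2,2-dimethyloxolan-3-yl]oxy}dimethylsilane
Conditions: TBSOTf, 2,6-lutidine, CH2Cl2, 0 °C
Reagents that add atoms: tert-butyldimethylsilyl triflate, CC(C)(C)[Si](C)(C)OS(=O)(=O)C(F)(F)F
Why: The silyl triflate silylates the hindered secondary alcohol next to the quaternary carbon, so C14'–OH stays distinguished from the C5' oxygen for the rest of the route.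

Step 9
Reactants: 12 tert-butyl{[(3S,5S)-5-[(2E,6E)-8-[(tert-butyldimethylsilyl)oxy]-6-methylocta-2,6-dien-2-yl]-2,2-dimethyloxolan-3-yl]oxy}dimethylsilane
Product: 13 (2E,6E)-7-[(2S,4S)-4-[(tert-butyldimethylsilyl)oxy]-5,5-dimethyloxolan-2-yl]-3-methylocta-2,6-dien-1-ol
Conditions: (+)-camphor-10-sulfonic acid (0.1 equiv), MeOH/CH2Cl2, 0 °C
Reagents that add atoms: none
Why: Acid-catalysed methanolysis cleaves a primary allylic silyl ether much faster than a secondary one flanked by a quaternary carbon (selective desilylation), so only C5'–OH should be freed.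

Step 10
Reactants: 13 (2E,6E)-7-[(2S,4S)-4-[(tert-butyldimethylsilyl)oxy]-5,5-dimethyloxolan-2-yl]-3-methylocta-2,6-dien-1-ol
Product: 14 (2E,6E)-7-[(2S,4S)-4-[(tert-butyldimethylsilyl)oxy]-5,5-dimethyloxolan-2-yl]-3-methylocta-2,6-dienal
Conditions: MnO2, CH2Cl2, rt
Reagents that add atoms: none
Why: MnO2 oxidises allylic alcohols chemoselectively and should give the β-methyl enal without E/Z isomerisation.

Step 11
Reactants: 14 (2E,6E)-7-[(2S,4S)-4-[(tert-butyldimethylsilyl)oxy]-5,5-dimethyloxolan-2-yl]-3-methylocta-2,6-dienal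
Product: 15 (4S,5E,9E)-10-[(2S,4S)-4-[(tert-butyldimethylsilyl)oxy]-5,5-dimethyloxolan-2-yl]-6-methylundeca-5,9-dien-1-yn-4-ol
Conditions: allenylboronic acid pinacol ester (1.5 equiv), (S)-3,3'-bis(2,4,6-triisopropylphenyl)-1,1'-binaphthyl-2,2'-diyl hydrogen phosphate (C50H57O4P, 10 mol %), 4 Å molecular sieves, toluene, 0 °C; aqueous work-up
Reagents that add atoms: allenylboronic acid pinacol ester, C=C=CB1OC(C)(C)C(C)(C)O1
Why: Chiral-phosphoric-acid-catalysed propargylation of an aldehyde with an allenylboronate (SE2' transfer through a closed six-membered transition state in which the acid binds a boronate oxygen and the formyl hydrogen) should give the homopropargylic alcohol; the catalyst alone controls the new C5' stereocentre, the remote ring stereocentres having no influence, and the (S)-acid is predicted to give (5'S).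

Step 12
Reactants: 16 4-methoxy-2-methylphenol
Product: 17 2-hydroxy-5-methoxy-3-methylbenzaldehyde
Conditions: MgCl2, Et3N, paraformaldehyde, MeCN, reflux
Reagents that add atoms: paraformaldehyde (formaldehyde), C=O
Why: Magnesium-mediated ortho-formylation of phenols (Casnati–Skattebøl reaction) is specific for the position ortho to OH, and only C6 is free.

Step 13
Reactants: 17 2-hydroxy-5-methoxy-3-methylbenzaldehyde
Product: 18 2,5-dimethoxy-3-methylbenzaldehyde
Conditions: MeI, K2CO3, DMF, rt
Reagents that add atoms: iodomethane, CI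
Why: Williamson O-methylation of the phenol completes the dimethyl ether that serves as the quinone precursor.

Step 14
Reactants: 18 2,5-dimethoxy-3-methylbenzaldehyde
Product: 19 (2,5-dimethoxy-3-methylphenyl)methanol
Conditions: NaBH4, MeOH, 0 °C
Reagents that add atoms: none
Why: Borohydride reduction of the aryl aldehyde gives the benzylic alcohol.

Step 15
Reactants: 19 (2,5-dimethoxy-3-methylphenyl)methanol
Product: 20 1-(chloromethyl)-2,5-dimethoxy-3-methylbenzene
Conditions: SOCl2, CH2Cl2, 0 °C
Reagents that add atoms: thionyl chloride, O=S(Cl)Cl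
Why: Chlorodehydroxylation through the chlorosulfite gives the electron-rich benzylic chloride, which is used promptly.

Step 16
Reactants: 15 (4S,5E,9E)-10-[(2S,4S)-4-[(tert-butyldimethylsilyl)oxy]-5,5-dimethyloxolan-2-yl]-6-methylundeca-5,9-dien-1-yn-4-ol; 20 1-(chloromethyl)-2,5-dimethoxy-3-methylbenzene
Product: 22 (2E,5S,6E,10E)-1-(2,5-dimethoxy-3-methylphenyl)-11-[(2S,4S)-4-[(tert-butyldimethylsilyl)oxy]-5,5-dimethyloxolan-2-yl]-3,7-dimethyldodeca-2,6,10-trien-5-ol, via alkenylalane 21 (not isolated)
Conditions: Me3Al (3.5 equiv), Cp2ZrCl2 (0.5 equiv), CH2Cl2, 0 °C to rt; volatiles removed; then 20, NiCl2(PPh3)2 (5 mol %) reduced by n-BuLi (10 mol %) to zerovalent nickel, THF, rt; cold 1 M HCl work-up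
Reagents that add atoms: trimethylaluminium, C[Al](C)C
Why: Negishi zirconium-catalysed methylalumination adds Me and Al syn across the terminal alkyne (Me to C3', Al to C2') while the hydroxyl is carried as its aluminium alkoxide, and nickel-catalysed cross-coupling of alkenylalane 21 with the benzylic chloride proceeds with retention, so the (2'E)-trisubstituted alkene and the aryl–C1' link should arise in one flask.

Step 17
Reactants: 22 (2E,5S,6E,10E)-1-(2,5-dimethoxy-3-methylphenyl)-11-[(2S,4S)-4-[(tert-butyldimethylsilyl)oxy]-5,5-dimethyloxolan-2-yl]-3,7-dimethyldodeca-2,6,10-trien-5-ol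
Product: 23 (2E,5S,6E,10E)-1-(2,5-dimethoxy-3-methylphenyl)-11-[(2S,4S)-4-[(tert-butyldimethylsilyl)oxy]-5,5-dimethyloxolan-2-yl]-3,7-dimethyldodeca-2,6,10-trien-5-yl acetate
Conditions: Ac2O, pyridine, 4-(dimethylamino)pyridine (0.1 equiv), CH2Cl2, 0 °C to rt
Reagents that add atoms: acetic anhydride, CC(=O)OC(C)=O
Why: Nucleophile-catalysed acetylation of the only free hydroxyl installs the C5' acetate with retention.

Step 18
Reactants: 23 (2E,5S,6E,10E)-1-(2,5-dimethoxy-3-methylphenyl)-11-[(2S,4S)-4-[(tert-butyldimethylsilyl)oxy]-5,5-dimethyloxolan-2-yl]-3,7-dimethyldodeca-2,6,10-trien-5-yl acetate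
Product: 24 (2E,5S,6E,10E)-1-(2,5-dimethoxy-3-methylphenyl)-11-[(2S,4S)-4-hydroxy-5,5-dimethyloxolan-2-yl]-3,7-dimethyldodeca-2,6,10-trien-5-yl acetate
Conditions: HF·pyridine, pyridine, THF, 0 °C to rt
Reagents that add atoms: none
Why: Fluoride cleavage of the remaining silyl ether under buffered, non-basic conditions should leave the allylic acetate and the allylic ring ether in place.

Step 19
Reactants: 24 (2E,5S,6E,10E)-1-(2,5-dimethoxy-3-methylphenyl)-11-[(2S,4S)-4-hydroxy-5,5-dimethyloxolan-2-yl]-3,7-dimethyldodeca-2,6,10-trien-5-yl acetate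
Product: 25 (2E,5S,6E,10E)-11-[(2S,4S)-4-hydroxy-5,5-dimethyloxolan-2-yl]-3,7-dimethyl-1-(5-methyl-3,6-dioxocyclohexa-1,4-dien-1-yl)dodeca-2,6,10-trien-5-yl acetate (CNP0106310.2)
Conditions: (NH4)2Ce(NO3)6 (2.5 equiv), MeCN/H2O 2:1, 0 °C
Reagents that add atoms: water, O
Why: Oxidative demethylation of the 1,4-dimethoxyarene by two equivalents of tetravalent cerium, with water supplying the quinone oxygens, should give the 2,6-disubstituted 1,4-benzoquinone, and the alkenes, the acetate and the secondary alcohol tolerate the brief cold oxidation.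

**Compound list**

1 | geraniol, (2E)-3,7-dimethylocta-2,6-dien-1-ol | CC(C)=CCC/C(C)=C/CO | starting material
2 | tert-butyl{[(2E)-3,7-dimethylocta-2,6-dien-1-yl]oxy}dimethylsilane | CC(C)(C)[Si](C)(C)OC/C=C(\C)CCC=C(C)C | intermediate
3 | (2E,6E)-8-[(tert-butyldimethylsilyl)oxy]-2,6-dimethylocta-2,6-dien-1-ol | CC(C)(C)[Si](C)(C)OC/C=C(\C)CC/C=C(\C)CO | intermediate (not isolated)
4 | (2E,6E)-8-[(tert-butyldimethylsilyl)oxy]-2,6-dimethylocta-2,6-dienal | CC(C)(C)[Si](C)(C)OC/C=C(\C)CC/C=C(\C)C=O | intermediate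
5 | 2-hydroxy-2-methylpropanoic acid (2-hydroxyisobutyric acid) | CC(C)(O)C(=O)O | starting material
6 | trimethylsilyl 2-methyl-2-[(trimethylsilyl)oxy]propanoate | CC(C)(O[Si](C)(C)C)C(=O)O[Si](C)(C)C | intermediate
7 | 2-[(2E,6E)-8-[(tert-butyldimethylsilyl)oxy]-6-methylocta-2,6-dien-2-yl]-5,5-dimethyl-1,3-dioxolan-4-one, racemic at C2 | CC(C)(C)[Si](C)(C)OC/C=C(\C)CC/C=C(\C)C1OC(=O)C(C)(C)O1 | intermediate
8 | 2-[(2E,6E)-8-[(tert-butyldimethylsilyl)oxy]-6-methylocta-2,6-dien-2-yl]-5,5-dimethyl-4-methylidene-1,3-dioxolane, racemic at C2 | CC(C)(C)[Si](C)(C)OC/C=C(\C)CC/C=C(\C)C1OC(=C)C(C)(C)O1 | intermediate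
9 | oxocarbenium enol ion pair (cation shown; counter-ion is the phosphoramidate of the acid) | CC(C)(C)[Si](C)(C)OC/C=C(\C)CC/C=C(\C)C=[O+]C(C)(C)C(O)=C | intermediate (not isolated)
10 | (5S)-5-[(2E,6E)-8-[(tert-butyldimethylsilyl)oxy]-6-methylocta-2,6-dien-2-yl]-2,2-dimethyloxolan-3-one | CC(C)(C)[Si](C)(C)OC/C=C(\C)CC/C=C(\C)[C@@H]1CC(=O)C(C)(C)O1 | intermediate
11 | (3S,5S)-5-[(2E,6E)-8-[(tert-butyldimethylsilyl)oxy]-6-methylocta-2,6-dien-2-yl]-2,2-dimethyloxolan-3-ol | CC(C)(C)[Si](C)(C)OC/C=C(\C)CC/C=C(\C)[C@@H]1C[C@H](O)C(C)(C)O1 | intermediate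
12 | tert-butyl{[(3S,5S)-5-[(2E,6E)-8-[(tert-butyldimethylsilyl)oxy]-6-methylocta-2,6-dien-2-yl]-2,2-dimethyloxolan-3-yl]oxy}dimethylsilane | CC(C)(C)[Si](C)(C)OC/C=C(\C)CC/C=C(\C)[C@@H]1C[C@H](O[Si](C)(C)C(C)(C)C)C(C)(C)O1 | intermediate
13 | (2E,6E)-7-[(2S,4S)-4-[(tert-butyldimethylsilyl)oxy]-5,5-dimethyloxolan-2-yl]-3-methylocta-2,6-dien-1-ol | OC/C=C(\C)CC/C=C(\C)[C@@H]1C[C@H](O[Si](C)(C)C(C)(C)C)C(C)(C)O1 | intermediate
14 | (2E,6E)-7-[(2S,4S)-4-[(tert-butyldimethylsilyl)oxy]-5,5-dimethyloxolan-2-yl]-3-methylocta-2,6-dienal | O=C/C=C(\C)CC/C=C(\C)[C@@H]1C[C@H](O[Si](C)(C)C(C)(C)C)C(C)(C)O1 | intermediate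
15 | (4S,5E,9E)-10-[(2S,4S)-4-[(tert-butyldimethylsilyl)oxy]-5,5-dimethyloxolan-2-yl]-6-methylundeca-5,9-dien-1-yn-4-ol | C#CC[C@H](O)/C=C(\C)CC/C=C(\C)[C@@H]1C[C@H](O[Si](C)(C)C(C)(C)C)C(C)(C)O1 | intermediate
16 | 4-methoxy-2-methylphenol | COc1ccc(O)c(C)c1 | starting material
17 | 2-hydroxy-5-methoxy-3-methylbenzaldehyde | COc1cc(C)c(O)c(C=O)c1 | intermediate
18 | 2,5-dimethoxy-3-methylbenzaldehyde | COc1cc(C)c(OC)c(C=O)c1 | intermediate
19 | (2,5-dimethoxy-3-methylphenyl)methanol | COc1cc(C)c(OC)c(CO)c1 | intermediate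
20 | 1-(chloromethyl)-2,5-dimethoxy-3-methylbenzene | COc1cc(C)c(OC)c(CCl)c1 | intermediate
21 | (E)-alkenyl(dimethyl)alane of 15, hydroxyl as dimethylaluminium alkoxide | C[Al](C)/C=C(\C)C[C@H](O[Al](C)C)/C=C(\C)CC/C=C(\C)[C@@H]1C[C@H](O[Si](C)(C)C(C)(C)C)C(C)(C)O1 | intermediate (not isolated)
22 | (2E,5S,6E,10E)-1-(2,5-dimethoxy-3-methylphenyl)-11-[(2S,4S)-4-[(tert-butyldimethylsilyl)oxy]-5,5-dimethyloxolan-2-yl]-3,7-dimethyldodeca-2,6,10-trien-5-ol | COc1cc(C)c(OC)c(C/C=C(\C)C[C@H](O)/C=C(\C)CC/C=C(\C)[C@@H]2C[C@H](O[Si](C)(C)C(C)(C)C)C(C)(C)O2)c1 | intermediate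
23 | (2E,5S,6E,10E)-1-(2,5-dimethoxy-3-methylphenyl)-11-[(2S,4S)-4-[(tert-butyldimethylsilyl)oxy]-5,5-dimethyloxolan-2-yl]-3,7-dimethyldodeca-2,6,10-trien-5-yl acetate | COc1cc(C)c(OC)c(C/C=C(\C)C[C@H](OC(C)=O)/C=C(\C)CC/C=C(\C)[C@@H]2C[C@H](O[Si](C)(C)C(C)(C)C)C(C)(C)O2)c1 | intermediate
24 | (2E,5S,6E,10E)-1-(2,5-dimethoxy-3-methylphenyl)-11-[(2S,4S)-4-hydroxy-5,5-dimethyloxolan-2-yl]-3,7-dimethyldodeca-2,6,10-trien-5-yl acetate | COc1cc(C)c(OC)c(C/C=C(\C)C[C@H](OC(C)=O)/C=C(\C)CC/C=C(\C)[C@@H]2C[C@H](O)C(C)(C)O2)c1 | intermediate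
25 | (2E,5S,6E,10E)-11-[(2S,4S)-4-hydroxy-5,5-dimethyloxolan-2-yl]-3,7-dimethyl-1-(5-methyl-3,6-dioxocyclohexa-1,4-dien-1-yl)dodeca-2,6,10-trien-5-yl acetate | CC(=O)O[C@H](/C=C(\C)CC/C=C(\C)[C@@H]1C[C@H](O)C(C)(C)O1)C/C(C)=C/CC1=CC(=O)C=C(C)C1=O | target

**Step count and risks**

Total step count: 19. Longest linear sequence: 14 steps (steps 1, 2, 4 to 11 and 16 to 19, from geraniol).

Most likely to fail, first: step 6. The chiral ion pair may discriminate the two faces of the oxocarbenium ion poorly. The enol ether may instead be protonated on carbon and hydrolysed by traces of water. The conjugated oxocarbenium ion may lose a proton from C9' or close at C10' to a seven-membered ring, and reversal of the closure would erode the enantiomeric purity. The fallback uses known chemistry and sets out from 8. Treatment with Me2AlCl in CH2Cl2 at −78 °C, the established achiral aluminium-promoted Petasis–Ferrier rearrangement, should give the racemic ketone F1. The reduction conditions of step 7 then act as a parallel kinetic resolution: the (5S)-enantiomer gives 11, and the (5R)-enantiomer gives the 3,5-trans alcohol F2, which is separated by chromatography. The route is rejoined at 11, at the cost of at most half of the material.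

Second: step 16. The aluminium alkoxide may slow the methylalumination or lower its regioselectivity, the alkenylalane may be protonated before coupling, and the electron-rich benzylic chloride may self-condense under Lewis-acidic conditions. The fallback sets out from 15 and separates the two events. Methylalumination as before, followed by iodinolysis with I2, should give the isolable (E)-vinyl iodide F3. Chloride 20 is converted with zinc dust and LiCl in THF into the benzylzinc chloride F4. A Negishi cross-coupling of F3 with F4 catalysed by Pd(PPh3)4 (zerovalent palladium) in THF then gives 22, where the route is rejoined.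

Third: step 11. The β,β-disubstituted enal may react sluggishly and with poor facial selectivity, and allenyl transfer may compete with propargyl transfer. The fallback sets out from 14. Barbier propargylation with propargyl bromide and zinc in THF should give the homopropargylic alcohol as a mixture of C5' epimers F5. A Sharpless kinetic resolution with Ti(Oi-Pr)4, diisopropyl D-tartrate and t-BuOOH at −20 °C should then epoxidise the (5'R)-epimer to the epoxy alcohol F6 and leave the (5'S)-epimer, which is 15, where the route is rejoined.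

**Further compounds**

F1 | step 6 | 5-[(2E,6E)-8-[(tert-butyldimethylsilyl)oxy]-6-methylocta-2,6-dien-2-yl]-2,2-dimethyloxolan-3-one, racemic | CC(C)(C)[Si](C)(C)OC/C=C(\C)CC/C=C(\C)C1CC(=O)C(C)(C)O1
F2 | step 6 | (3S,5R)-5-[(2E,6E)-8-[(tert-butyldimethylsilyl)oxy]-6-methylocta-2,6-dien-2-yl]-2,2-dimethyloxolan-3-ol (3,5-trans) | CC(C)(C)[Si](C)(C)OC/C=C(\C)CC/C=C(\C)[C@H]1C[C@H](O)C(C)(C)O1
F3 | step 16 | (1E,4S,5E,9E)-1-iodo-2,6-dimethyl-10-[(2S,4S)-4-[(tert-butyldimethylsilyl)oxy]-5,5-dimethyloxolan-2-yl]undeca-1,5,9-trien-4-ol | I/C=C(\C)C[C@H](O)/C=C(\C)CC/C=C(\C)[C@@H]1C[C@H](O[Si](C)(C)C(C)(C)C)C(C)(C)O1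
F4 | step 16 | (2,5-dimethoxy-3-methylbenzyl)zinc chloride | COc1cc(C)c(OC)c(C[Zn]Cl)c1
F5 | step 11 | (5E,9E)-10-[(2S,4S)-4-[(tert-butyldimethylsilyl)oxy]-5,5-dimethyloxolan-2-yl]-6-methylundeca-5,9-dien-1-yn-4-ol, mixture of C4 epimers | C#CCC(O)/C=C(\C)CC/C=C(\C)[C@@H]1C[C@H](O[Si](C)(C)C(C)(C)C)C(C)(C)O1
F6 | step 11 | (1R)-1-{(2R,3R)-3-methyl-3-[(3E)-4-[(2S,4S)-4-[(tert-butyldimethylsilyl)oxy]-5,5-dimethyloxolan-2-yl]pent-3-en-1-yl]oxiran-2-yl}but-3-yn-1-ol | C#CC[C@@H](O)[C@H]1O[C@]1(C)CC/C=C(\C)[C@@H]2C[C@H](O[Si](C)(C)C(C)(C)C)C(C)(C)O2
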